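**Plan**

- Retrosynthesis first cuts both bonds at the stereogenic carbon (to C5' of ring B and to the styryl carbon), giving cajanin, 2,4-dimethoxybenzaldehyde and an (E)-styrylboronic acid.
- Next, C2 of ring C is removed, then the C4a–C5 bond of ring A is cut to a linear 3,5,7-triketo ester, and last the chain bond between its C6 and C7 is cut to methyl 3,5-dioxohexanoate and an arylacetic amide.
- Enabling feature: ring A is a phloroglucinol ring with oxygen on C5, C7 and C8a and the C4 acyl group on C4a, which is the pattern of a triketo ester folded so that the carbon between two ketones meets the ester carbon.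
- Forward order: chain joined by trianion acylation; ring A closed by Claisen folding; ring C closed with a one-carbon amide acetal; O7 methylated; MOM groups removed; stereogenic carbon built at C5' by a three-component condensation; silyl ether removed.
- Stereochemistry: the single (R) centre comes from the chiral 3,3'-dibromo-BINOL catalyst, which directs styryl transfer from boron to one face of an ortho-quinone methide; the E alkene comes from syn-hydroboration of an aryl alkyne.

Key step: step 5

Assumption: the (R)-antipode of 3,3'-dibromo-1,1'-bi-2-naphthol is taken to be the one that gives the (R) centre; if a model run shows the opposite sense, the (S)-catalyst is used and nothing else changes.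

**Route**

Step 1
Reactants: 1 2,4-dihydroxyphenylacetic acid
Product: 2 methyl 2-(2,4-dihydroxyphenyl)acetate
Conditions: MeOH, H2SO4 (cat.), reflux
Reagents that add atoms: methanol, CO
Why: Fischer esterification; any benzofuranone formed by lactonisation onto the 2-OH is reopened by methanol under the same acid, so the methyl ester should be the end point.

Step 2
Reactants: 2 methyl 2-(2,4-dihydroxyphenyl)acetate
Product: 3 methyl 2-[2,4-bis(methoxymethoxy)phenyl]acetate
Conditions: MeOCH2Cl (3 equiv), iPr2NEt (4 equiv), Bu4NI (cat.), CH2Cl2, 0 °C to rt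
Reagents that add atoms: chloromethyl methyl ether, COCCl
Why: Williamson-type O-alkylation of both phenols by an alpha-chloro ether; the MOM acetals are inert to the amide bases, methoxide and carbonate of steps 3 to 7 and leave together in one acid step.

Step 3
Reactants: 3 methyl 2-[2,4-bis(methoxymethoxy)phenyl]acetate
Product: 4 2-[2,4-bis(methoxymethoxy)phenyl]-N-methoxy-N-methylacetamide
Conditions: MeNH(OMe)·HCl (1.5 equiv), iPrMgCl (3.0 equiv), THF, −20 to 0 °C
Reagents that add atoms: N,O-dimethylhydroxylamine hydrochloride, CNOC.Cl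
Why: ester aminolysis by the chloromagnesium amide of N,O-dimethylhydroxylamine (Weinreb amide synthesis), a weakly basic nucleophile that should not enolise the arylacetate.

Step 4
Reactants: 5 methyl 3,5-dioxohexanoate; 4 2-[2,4-bis(methoxymethoxy)phenyl]-N-methoxy-N-methylacetamide
Product: 7 methyl 8-[2,4-bis(methoxymethoxy)phenyl]-3,5,7-trioxooctanoate, via trilithium trianion 6 (not isolated)
Conditions: 5, LiN(iPr)2 (3.2 equiv), THF, −78 to 0 °C; then 4 (0.85 equiv), −78 to −20 °C; cold aq. NH4Cl; crude 7 used at once
Reagents that add atoms: none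
Why: acylation of a 1,3,5-tricarbonyl trianion at its terminal, last-formed and most nucleophilic carbanion (polyketide-type chain extension), here by a Weinreb amide whose chelated tetrahedral adduct holds the acyl group until work-up, so the more acidic product can neither quench the trianion nor be acylated twice.

Step 5
Reactants: 7 methyl 8-[2,4-bis(methoxymethoxy)phenyl]-3,5,7-trioxooctanoate
Product: 8 2-[2,4-bis(methoxymethoxy)phenyl]-1-(2,4,6-trihydroxyphenyl)ethan-1-one
Conditions: Mg(OMe)2 (4 equiv), degassed MeOH, rt to 50 °C, Ar; then cold 1 M HCl to pH 4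
Reagents that add atoms: none
Why: Mg(OMe)2 should turn all three ketones of 7 into magnesium-chelated enolates, so that the methyl ester carbon C1 is the only electrophilic carbonyl left; the enolate carbon C6, flanked by the C5 and C7 oxygens, adds to it, methoxide leaves, and the cyclohexane-1,3,5-trione tautomerises to the phloroglucinol. The closest known reaction is the biomimetic Claisen cyclisation of 3,5,7-triketo esters and of tetraacetic lactone to acylphloroglucinols with Mg(OMe)2 or KOH. Ring A closes in the 6-(enolendo)-exo-trig mode, making the bond that is C4a–C5 of the isoflavone, while chain carbon C7 stays outside the ring as the future C4 carbonyl with C8 and ring B attached. No stereocentre is formed. The selectivity needed is Claisen closure over aldol closure of C2 onto the C7 ketone, which would give a resorcylate; the methyl ester (not the acid, whose carboxylate cannot be attacked), the water-free alkoxide medium and full enolisation of the ketones should secure it, and the benzylic C8 next to the C7 enolate is not deprotonated and so should not compete. The MOM acetals are stable to methoxide.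

Step 6
Reactants: 8 2-[2,4-bis(methoxymethoxy)phenyl]-1-(2,4,6-trihydroxyphenyl)ethan-1-one
Product: 10 3-[2,4-bis(methoxymethoxy)phenyl]-5,7-dihydroxy-4H-chromen-4-one, via enaminone 9 (not isolated)
Conditions: Me2NCH(OMe)2 (1.5 equiv), THF, 60 °C; dilute aq. AcOH work-up
Reagents that add atoms: N,N-dimethylformamide dimethyl acetal, COC(OC)N(C)C
Why: condensation of the deoxybenzoin methylene with the amide acetal gives an enaminone, and addition–elimination by either of the two equivalent ortho-phenols expels dimethylamine and closes ring C, the standard one-carbon isoflavone synthesis from a 2-hydroxydeoxybenzoin.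

Step 7
Reactants: 10 3-[2,4-bis(methoxymethoxy)phenyl]-5,7-dihydroxy-4H-chromen-4-one
Product: 11 3-[2,4-bis(methoxymethoxy)phenyl]-5-hydroxy-7-methoxy-4H-chromen-4-one
Conditions: MeI (1.1 equiv), K2CO3 (1.2 equiv), acetone, rt
Reagents that add atoms: iodomethane, CI
Why: Williamson methylation of the acidic, unchelated 7-OH; the 5-OH is held in a hydrogen bond to the C4 carbonyl and should stay free with one equivalent of electrophile.

Step 8
Reactants: 11 3-[2,4-bis(methoxymethoxy)phenyl]-5-hydroxy-7-methoxy-4H-chromen-4-one
Product: 12 cajanin, 3-(2,4-dihydroxyphenyl)-5-hydroxy-7-methoxy-4H-chromen-4-one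
Conditions: 3 M HCl, MeOH–THF, 50 °C
Reagents that add atoms: none
Why: acid-catalysed transacetalisation of the two aryl MOM ethers to methanol; the aryl methyl ether, the chromone and the phenols are stable to these conditions.

Step 9
Reactants: 13 4-[(tert-butyldimethylsilyl)oxy]benzaldehyde
Product: 14 tert-butyl(4-ethynylphenoxy)dimethylsilane
Conditions: Me3SiCHN2 (1.2 equiv), LiN(iPr)2 (1.2 equiv), THF, −78 °C to rt; aq. NH4Cl
Reagents that add atoms: (trimethylsilyl)diazomethane, C[Si](C)(C)C=[N+]=[N-]
Why: Colvin homologation: addition of lithiated silyldiazomethane, Peterson elimination, loss of N2 and 1,2-hydrogen shift of the alkylidene carbene give the terminal alkyne without the carbonate–methanol medium that would cleave the aryl silyl ether.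

Step 10
Reactants: 14 tert-butyl(4-ethynylphenoxy)dimethylsilane
Product: 16 [(E)-2-(4-{[tert-butyl(dimethyl)silyl]oxy}phenyl)ethenyl]boronic acid, via catechol boronate 15 (not isolated)
Conditions: catecholborane (1.2 equiv), Cy2BH (10 mol %), THF, rt; then H2O, rt
Reagents that add atoms: catecholborane, B1Oc2ccccc2O1; water, O
Why: syn, anti-Markovnikov hydroboration of a terminal aryl alkyne fixes the E geometry of the styryl unit, and hydrolysis of the catechol ester should give the storable boronic acid.

Step 11
Reactants: 12 cajanin; 16 [(E)-2-(4-{[tert-butyl(dimethyl)silyl]oxy}phenyl)ethenyl]boronic acid; 17 2,4-dimethoxybenzaldehyde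
Product: 20 5'-[(1R,2E)-3-(4-{[tert-butyl(dimethyl)silyl]oxy}phenyl)-1-(2,4-dimethoxyphenyl)prop-2-en-1-yl]-5,2',4'-trihydroxy-7-methoxyisoflavone, via diethyl boronate 18 (not isolated), via ortho-quinone methide 19 (not isolated)
Conditions: 16 (2.5 equiv), EtOH, 3 Å MS, CH2Cl2, rt, evaporate; then 12, 17 (1.2 equiv), (R)-3,3'-dibromo-1,1'-bi-2-naphthol (20 mol %), 4 Å MS, toluene–THF (5:1), 50 °C
Reagents that add atoms: none
Why: chiral-biphenol-catalysed three-component condensation of a phenol, an aldehyde and an alkenylboronate: boron-templated ortho-hydroxyalkylation at C5' (ortho to the 4'-OH and para to the 2'-OH, while ring A offers only the chelated 5-OH and a methyl ether) gives the ortho-quinone methide, and the BINOL-bound boronate on the quinone methide oxygen passes its styryl group to one face of the exocyclic carbon through a closed six-membered transition state, which sets the (R) centre.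

Step 12
Reactants: 20 5'-[(1R,2E)-3-(4-{[tert-butyl(dimethyl)silyl]oxy}phenyl)-1-(2,4-dimethoxyphenyl)prop-2-en-1-yl]-5,2',4'-trihydroxy-7-methoxyisoflavone
Product: 21 caraganin A
Conditions: Bu4NF (1.1 equiv), AcOH (1.1 equiv), THF, 0 °C
Reagents that add atoms: none
Why: fluoride cleavage of the aryl silyl ether under buffered, non-acidic conditions, which should neither ionise the doubly benzylic allylic centre nor add the 4'-OH across the styrene.

**Compound list**

1 | 2,4-dihydroxyphenylacetic acid | OC(=O)Cc1ccc(O)cc1O | starting material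
2 | methyl 2-(2,4-dihydroxyphenyl)acetate | COC(=O)Cc1ccc(O)cc1O | intermediate
3 | methyl 2-[2,4-bis(methoxymethoxy)phenyl]acetate | COCOc1ccc(CC(=O)OC)c(OCOC)c1 | intermediate
4 | 2-[2,4-bis(methoxymethoxy)phenyl]-N-methoxy-N-methylacetamide | COCOc1ccc(CC(=O)N(C)OC)c(OCOC)c1 | intermediate
5 | methyl 3,5-dioxohexanoate | COC(=O)CC(=O)CC(C)=O | starting material
6 | trilithium trianion of methyl 3,5-dioxohexanoate (C2, C4 and C6 deprotonated) | [Li+].[Li+].[Li+].[CH2-]C(=O)[CH-]C(=O)[CH-]C(=O)OC | intermediate
7 | methyl 8-[2,4-bis(methoxymethoxy)phenyl]-3,5,7-trioxooctanoate | COCOc1ccc(CC(=O)CC(=O)CC(=O)CC(=O)OC)c(OCOC)c1 | intermediate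
8 | 2-[2,4-bis(methoxymethoxy)phenyl]-1-(2,4,6-trihydroxyphenyl)ethan-1-one | COCOc1ccc(CC(=O)c2c(O)cc(O)cc2O)c(OCOC)c1 | intermediate
9 | (E)-2-[2,4-bis(methoxymethoxy)phenyl]-3-(dimethylamino)-1-(2,4,6-trihydroxyphenyl)prop-2-en-1-one | CN(C)/C=C(\c1ccc(OCOC)cc1OCOC)C(=O)c1c(O)cc(O)cc1O | intermediate
10 | 3-[2,4-bis(methoxymethoxy)phenyl]-5,7-dihydroxy-4H-chromen-4-one | COCOc1ccc(-c2coc3cc(O)cc(O)c3c2=O)c(OCOC)c1 | intermediate
11 | 3-[2,4-bis(methoxymethoxy)phenyl]-5-hydroxy-7-methoxy-4H-chromen-4-one | COCOc1ccc(-c2coc3cc(OC)cc(O)c3c2=O)c(OCOC)c1 | intermediate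
12 | cajanin, 3-(2,4-dihydroxyphenyl)-5-hydroxy-7-methoxy-4H-chromen-4-one | Oc1ccc(-c2coc3cc(OC)cc(O)c3c2=O)c(O)c1 | intermediate
13 | 4-[(tert-butyldimethylsilyl)oxy]benzaldehyde | CC(C)(C)[Si](C)(C)Oc1ccc(C=O)cc1 | starting material
14 | tert-butyl(4-ethynylphenoxy)dimethylsilane | CC(C)(C)[Si](C)(C)Oc1ccc(C#C)cc1 | intermediate
15 | 2-[(E)-2-(4-{[tert-butyl(dimethyl)silyl]oxy}phenyl)ethenyl]-1,3,2-benzodioxaborole | CC(C)(C)[Si](C)(C)Oc1ccc(/C=C/B2Oc3ccccc3O2)cc1 | intermediate
16 | [(E)-2-(4-{[tert-butyl(dimethyl)silyl]oxy}phenyl)ethenyl]boronic acid | CC(C)(C)[Si](C)(C)Oc1ccc(/C=C/B(O)O)cc1 | intermediate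
17 | 2,4-dimethoxybenzaldehyde | COc1ccc(C=O)c(OC)c1 | starting material
18 | diethyl [(E)-2-(4-{[tert-butyl(dimethyl)silyl]oxy}phenyl)ethenyl]boronate | CCOB(OCC)/C=C/c1ccc(O[Si](C)(C)C(C)(C)C)cc1 | intermediate
19 | ring B ortho-quinone methide, 3-{3-[(E)-(2,4-dimethoxyphenyl)methylidene]-6-hydroxy-4-oxocyclohexa-1,5-dien-1-yl}-5-hydroxy-7-methoxy-4H-chromen-4-one | O=C1C=C(O)C(-c2coc3cc(OC)cc(O)c3c2=O)=C/C1=C\c1ccc(OC)cc1OC | intermediate
20 | 3-{5-[(1R,2E)-3-(4-{[tert-butyl(dimethyl)silyl]oxy}phenyl)-1-(2,4-dimethoxyphenyl)prop-2-en-1-yl]-2,4-dihydroxyphenyl}-5-hydroxy-7-methoxy-4H-chromen-4-one | COc1ccc([C@H](/C=C/c2ccc(O[Si](C)(C)C(C)(C)C)cc2)c2cc(-c3coc4cc(OC)cc(O)c4c3=O)c(O)cc2O)c(OC)c1 | intermediate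
21 | caraganin A, 3-{5-[(1R,2E)-1-(2,4-dimethoxyphenyl)-3-(4-hydroxyphenyl)prop-2-en-1-yl]-2,4-dihydroxyphenyl}-5-hydroxy-7-methoxy-4H-chromen-4-one | COc1ccc([C@H](/C=C/c2ccc(O)cc2)c2cc(-c3coc4cc(OC)cc(O)c4c3=O)c(O)cc2O)c(OC)c1 | target

**Step count**

Total: 12 steps. Longest linear sequence: 10 steps (steps 1 to 8, 11 and 12, from 1 to 21); steps 9 and 10 are a two-step side branch that joins in step 11.

**Steps most likely to fail**

Step 11. Several processes may compete:
- hydroxyalkylation at C3' or on ring A instead of C5';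
- capture of the quinone methide by a second molecule of the phenol;
- loss of face selectivity because the 2'-OH also binds boron;
- onward addition of the 4'-OH across the electron-rich styrene to a 2,4-diarylchroman.

The fallback gives up catalytic control of the centre, makes it through an allyl cation and separates the enantiomers. It sets out from 12 and returns at 21. Claisen–Schmidt condensation of 2',4'-dimethoxyacetophenone with 4-hydroxybenzaldehyde (KOH, EtOH) gives (E)-1-(2,4-dimethoxyphenyl)-3-(4-hydroxyphenyl)prop-2-en-1-one F1. Luche reduction (NaBH4, CeCl3·7H2O, MeOH, 0 °C) gives racemic (E)-1-(2,4-dimethoxyphenyl)-3-(4-hydroxyphenyl)prop-2-en-1-ol F2. Friedel–Crafts allylation of 12 by F2 under a catalytic sulfonic acid (MeCN, 0 °C) gives racemic caraganin A F3. The regioisomer from attack at the other allyl terminus is removed by chromatography, and preparative chromatography on a chiral phase then delivers 21.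

Step 4. Proton transfer from the acidic benzylic CH2 of 4 to the strongly basic trianion may outrun acylation, and acylation at an inner carbon or early cyclisation of the product during work-up may lower the return. The fallback builds the same chain from a less basic dianion and a masked ester. It sets out from 4 and returns at 7. The dilithium dianion of 2,2-dimethyl-6-(2-oxopropyl)-4H-1,3-dioxin-4-one (LiN(iPr)2, THF, −78 °C) is acylated at its terminal carbon by 4 to give 6-{5-[2,4-bis(methoxymethoxy)phenyl]-2,4-dioxopentyl}-2,2-dimethyl-4H-1,3-dioxin-4-one F4. Heating F4 in toluene with methanol at 100 °C expels acetone by retro-[4+2] opening, and methanol captures the acylketene to give 7.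

Step 5. Aldol closure of C2 onto the C7 ketone, which is an alkyl ketone and more electrophilic than an aryl ketone, may compete with the Claisen mode, and the electron-rich product may oxidise in base if air is admitted. The fallback makes ring A from an existing phloroglucinol and drops the MOM groups. It sets out from 1 and returns at 12. Friedel–Crafts acylation of phloroglucinol by 1 in BF3·OEt2 at 85 °C gives 2-(2,4-dihydroxyphenyl)-1-(2,4,6-trihydroxyphenyl)ethan-1-one F5. DMF and MeSO2Cl in the same medium at 70 °C close ring C to 2'-hydroxygenistein F6. One equivalent of MeI with KHCO3 in DMF then methylates the most acidic 7-OH to give 12.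

**Further compounds**

F1 | step 11 | (E)-1-(2,4-dimethoxyphenyl)-3-(4-hydroxyphenyl)prop-2-en-1-one | COc1ccc(C(=O)/C=C/c2ccc(O)cc2)c(OC)c1
F2 | step 11 | racemic (E)-1-(2,4-dimethoxyphenyl)-3-(4-hydroxyphenyl)prop-2-en-1-ol | COc1ccc(C(O)/C=C/c2ccc(O)cc2)c(OC)c1
F3 | step 11 | racemic caraganin A | COc1ccc(C(/C=C/c2ccc(O)cc2)c2cc(-c3coc4cc(OC)cc(O)c4c3=O)c(O)cc2O)c(OC)c1
F4 | step 4 | 6-{5-[2,4-bis(methoxymethoxy)phenyl]-2,4-dioxopentyl}-2,2-dimethyl-4H-1,3-dioxin-4-one | COCOc1ccc(CC(=O)CC(=O)CC2=CC(=O)OC(C)(C)O2)c(OCOC)c1
F5 | step 5 | 2-(2,4-dihydroxyphenyl)-1-(2,4,6-trihydroxyphenyl)ethan-1-one | O=C(Cc1ccc(O)cc1O)c1c(O)cc(O)cc1O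
F6 | step 5 | 2'-hydroxygenistein, 3-(2,4-dihydroxyphenyl)-5,7-dihydroxy-4H-chromen-4-one | Oc1ccc(-c2coc3cc(O)cc(O)c3c2=O)c(O)c1
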